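**Plan**
1. Locants: ring A = C1–C5, C10 (C1 OAc, C4 CMe2, C5 OH, C10 Me); ring B = C5–C10 (C7 OAc); ring C = C8, C9, C11, C13, C14; lactone = C12, C13, C15, C16; C17 = ester carbon; α = face opposite the C10 methyl.
2. Cuts, in retrosynthetic order: epoxide oxygen (back to a C15=C16 enol lactone); C11–C13 (spiro-alkylation of a butenolide, ring C); C13=C15 (metathesis); C8–C14 (enolate + bromomethylfumarate); then C9–C10 and C5–C6 together (ring B).
3. Enabling feature: in ring B, O5 is β to the C7 oxygen (aldol retron) and C10 is 1,5 to C7 through C9–C8 (Michael retron); O1 is cis to C9 on ring A and syn-diaxial to O5, so one silicon on O1 can carry an ynone to C10 and then clamp O5.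
4. Forward: ring A ketone → silyl-ketal-tethered ynone → ring B in one Michael/aldol/silyl-transfer event → C8 side chain → butenolide → ring C by spirocyclization → epoxide.
5. Stereochemistry: C1 by enantioselective catalysis; C10 and C5 relayed from C1 in the key step; C9/C8 by dissolving-metal reduction and equilibration; C7 by O5-directed reduction; C13/C14 by allylic strain; C15/C16 by an anti bromohydrin closure.

Key step: step 5

Remark: the ligand antipode in step 1 is taken to be the one that gives the (3S)-boronate; both C2 epimers of 3 are usable because C2 (= C10) is enolized later.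

Step 1
Reactants: 1 2,6,6-trimethylcyclohex-2-en-1-one
Product: 3 (3S)-3-hydroxy-2,6,6-trimethylcyclohexan-1-one (C2 epimers), via boryl ketone 2 (not isolated)
Conditions: B2pin2, CuCl (5 mol %), NaOtBu, Josiphos-type bisphosphine, MeOH, THF, rt; then NaBO3·4H2O, THF/H2O, rt
Reagents that add atoms: sodium perborate, [Na+].[O-]OB=O
Why: Enantioselective copper-catalysed conjugate borylation of the enone followed by stereoretentive C–B oxidation should set C1 through the chiral copper–boryl complex, while the C10 epimer mixture does not matter.

Step 2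
Reactants: 3 (3S)-3-hydroxy-2,6,6-trimethylcyclohexan-1-one; 4 prop-2-yn-1-ol
Product: 6 (3S)-3-{[di(propan-2-yl)(prop-2-yn-1-yloxy)silyl]oxy}-2,6,6-trimethylcyclohexan-1-one, via chlorosilyl ether 5 (not isolated)
Conditions: iPr2SiCl2 (1.5 equiv), imidazole, CH2Cl2, 0 °C; then 4 (3 equiv), 0 °C → rt
Reagents that add atoms: dichlorodi(propan-2-yl)silane, CC(C)[Si](Cl)(Cl)C(C)C
Why: Stepwise silyl ether formation at a dichlorosilane (temporary silicon connection) should silylate the hindered secondary alcohol first and cap the remaining Si–Cl with the primary alcohol, leaving C1 untouched.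

Step 3
Reactants: 6 silyl ketal
Product: 7 trimethylsilyl enol ether of 6 (C5=C10 double bond)
Conditions: Me3SiOTf, Et3N, CH2Cl2, 0 °C → rt
Reagents that add atoms: trimethylsilyl trifluoromethanesulfonate, C[Si](C)(C)OS(=O)(=O)C(F)(F)F
Why: Soft enolization with a silyl triflate and an amine should give one regiodefined tetrasubstituted silyl enol ether, because the ketone has a single α-hydrogen (C10–H), and both C10 epimers converge.

Step 4
Reactants: 7 trimethylsilyl enol ether; 8 N-methoxy-N-methylacetamide
Product: 9 tethered ynone (O–CH2–C≡C–C(=O)CH3 on silicon)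
Conditions: LiN(SiMe3)2, THF, −78 °C; then 8, −78 → 0 °C; aq NH4Cl
Reagents that add atoms: none
Why: Acylation of the lithium acetylide with a Weinreb amide should give the ynone without over-addition, and the amide base should spare the silyl enol ether and the silyl ketal at low temperature.

Step 5
Reactants: 9 tethered ynone
Product: 12 silylene-bridged 11-hydroxy enone (rings A/B trans, C7 ketone, C8=C9), via (E)-enone 10 (not isolated), via tethered ketol 11 (not isolated)
Conditions: Bu4N[Ph3SiF2] (1.1 equiv), HN(SiMe3)2 (1.0 equiv), THF, −78 → 0 °C; aq NH4Cl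
Reagents that add atoms: none
Why: Proposed new method: fluoride removes only the trimethylsilyl group of the enol ether and frees the C10 enolate, which adds through the seven-membered silyl-ketal tether to the ynone β-carbon C9 (7-exo-dig, C9–C10 bond); HN(SiMe3)2 protonates the allenolate at C8 from the open side to give the (E)-enone 10, and the amide formed removes a C6 hydrogen so that the dienolate closes ring B on the C5 ketone (6-enolexo aldol, C5–C6 bond) to give 11. The closest known reaction types are the fluoride-promoted Michael addition of silyl enol ethers, the Robinson-type Michael–aldol annulation stopped at the ketol stage and the temporary silicon connection. C10 is controlled by the tether, which can reach only the enolate face that carries O1, so C9 ends cis and the methyl group trans to O1. C5 is controlled by the chair of ring A in which C9 is equatorial and the O1–Si bond axial: this bond blocks axial entry at the C5 carbonyl, C6 enters equatorially and O5 becomes axial, syn to O1. The axial alkoxide then takes the silicon from the allylic oxygen (six-membered silylene, release of the less basic primary alkoxide), which protects the aldol from retro-aldol and dehydration and gives 12. The step needs fluoride to select the labile Si–O(enol) bond over the hindered silyl ketal and the Michael addition to outrun proton transfer from the acetyl group; low temperature, one equivalent of fluoride and the intramolecular, highly electrophilic ynone should secure both.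

Step 6
Reactants: 13 prop-2-en-1-yl prop-2-enoate (allyl acrylate); 14 methyl 2-oxoacetate (methyl glyoxylate)
Product: 15 1-allyl 4-methyl 3-hydroxy-2-methylidenebutanedioate (racemic)
Conditions: DABCO (20 mol %), neat or THF, rt
Reagents that add atoms: none
Why: The Morita–Baylis–Hillman reaction of an acrylate with the highly electrophilic glyoxylate should join the two, and the new stereocenter is erased in the next step.

Step 7
Reactants: 15 Baylis–Hillman alcohol
Product: 16 1-allyl 4-methyl (2Z)-2-(bromomethyl)but-2-enedioate
Conditions: PBr3, Et2O, 0 °C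
Reagents that add atoms: phosphorus tribromide, BrP(Br)Br
Why: Bromination of a Baylis–Hillman alcohol with allylic transposition (SN2′) should give the conjugated trisubstituted alkene with the bromomethyl group.

Step 8
Reactants: 12 silylene-bridged 11-hydroxy enone; 16 bromomethylfumarate
Product: 17 hydroxy keto diester (9α-H, 8β-H; C8 bears CH(CO2Me)–C(=CH2)–CO2allyl, C14 epimers; C9 bears CH2OH)
Conditions: Li (2.5 equiv), NH3(l)/THF, −78 °C; isoprene; NH3 off; 16 (1.5 equiv), THF, −78 → −30 °C; AcOH
Reagents that add atoms: none
Why: In this Stork reductive alkylation the dissolving metal reduces the enone, the substrate's own hydroxyl protonates C9 axially (H anti to the angular methyl, CH2O equatorial), and the regiodefined C8 lithium enolate adds to 16 by conjugate addition–elimination (SN2′), with C8 settling as the equatorial, epimerizable ketone α-center.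

Step 9
Reactants: 17 hydroxy keto diester
Product: 18 primary iodide (C11–I)
Conditions: I2, PPh3, imidazole, CH2Cl2, 0 °C
Reagents that add atoms: iodine, II
Why: Garegg–Samuelsson (Appel-type) iodination should convert the only free hydroxyl, a primary one, since the 1,5-diol is masked as the silylene.

Step 10
Reactants: 18 primary iodide
Product: 19 butenolide (C14 bears CO2Me and a 2-oxo-2,5-dihydrofuran-3-yl group)
Conditions: second-generation Grubbs catalyst (10 mol %), CH2Cl2, 40 °C
Reagents that add atoms: none
Why: Ring-closing metathesis of the allyl 2-substituted acrylate should give the α-substituted butenolide with loss of ethene and without touching a stereocenter.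

Step 11
Reactants: 19 butenolide
Product: 20 1α,5α-diol (C7 ketone)
Conditions: HF·pyridine, THF, 0 °C → rt
Reagents that add atoms: none
Why: Fluoride cleavage of the dialkoxysilane under buffered acidic conditions should free the C1 and C5 hydroxyls without retro-aldol.

Step 12
Reactants: 20 1α,5α-diol
Product: 21 1α,5α,7β-triol
Conditions: Me4NBH(OAc)3, MeCN/AcOH, −30 → −20 °C
Reagents that add atoms: none
Why: In this Evans–Saksena reduction the axial C5 hydroxyl binds the borohydride and delivers hydride intramolecularly to the α-face of the C7 ketone, which should give the equatorial 7β-alcohol (1,3-anti).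

Step 13
Reactants: 21 triol
Product: 22 1α,7β-diacetate (5α-OH free)
Conditions: Ac2O, Et3N, DMAP (cat.), CH2Cl2, 0 °C → rt
Reagents that add atoms: acetic anhydride, CC(=O)OC(C)=O
Why: DMAP-catalysed acetylation should esterify the two secondary alcohols and leave the hindered tertiary C5 hydroxyl free.

Step 14
Reactants: 22 diacetate
Product: 23 spiro enol lactone (target without the epoxide oxygen, C15=C16)
Conditions: Cs2CO3, DMF, rt
Reagents that add atoms: none
Why: Intramolecular α-alkylation of the butenolide dienolate by the primary iodide (5-exo-tet) should form ring C and the spiro center, because allylic 1,3-strain places the C14 hydrogen beside the enolate oxygen and the ester beside C15, while the C14 epimers interconvert through the ester enolate and the one with the ester trans to C7 cyclizes.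

Step 15
Reactants: 23 spiro enol lactone
Product: 24 bromo lactol (15-bromo on the face of C11, 16-hydroxy, C16 epimers)
Conditions: NBS, THF/H2O (4:1), 0 °C
Reagents that add atoms: N-bromosuccinimide, O=C1CCC(=O)N1Br; water, O
Why: In this bromohydrin formation on the enol lactone, bromine should add to C15 on the face away from the cis C14 ester and water to the acyloxy-stabilized cationic carbon C16.

Step 16
Reactants: 24 bromo lactol
Product: 25 spirocaesalmin
Conditions: Et3N, CH2Cl2, 0 °C
Reagents that add atoms: none
Why: Base-induced halohydrin-to-epoxide closure (intramolecular SN2 with inversion at C15, C16 adjusting by lactol epimerization) should place the epoxide oxygen syn to C14, as in the target.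

**Compound list**
1 | 2,6,6-trimethylcyclohex-2-en-1-one | CC1=CCCC(C)(C)C1=O | starting material
2 | (3S)-2,6,6-trimethyl-3-(4,4,5,5-tetramethyl-1,3,2-dioxaborolan-2-yl)cyclohexan-1-one (C2 epimers) | CC1(C)CC[C@H](B2OC(C)(C)C(C)(C)O2)C(C)C1=O | intermediate (not isolated)
3 | (3S)-3-hydroxy-2,6,6-trimethylcyclohexan-1-one (C2 epimers) | CC1(C)CC[C@H](O)C(C)C1=O | intermediate
4 | prop-2-yn-1-ol | C#CCO | starting material
5 | (3S)-3-{[chlorodi(propan-2-yl)silyl]oxy}-2,6,6-trimethylcyclohexan-1-one | CC1(C)CC[C@H](O[Si](Cl)(C(C)C)C(C)C)C(C)C1=O | intermediate (not isolated)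
6 | (3S)-3-{[di(propan-2-yl)(prop-2-yn-1-yloxy)silyl]oxy}-2,6,6-trimethylcyclohexan-1-one | CC1(C)CC[C@H](O[Si](OCC#C)(C(C)C)C(C)C)C(C)C1=O | intermediate
7 | trimethylsilyl enol ether of 6 (2,6,6-trimethyl-1-trimethylsilyloxycyclohex-1-ene carrying the silyl ketal at C3) | CC1(C)CC[C@H](O[Si](OCC#C)(C(C)C)C(C)C)C(C)=C1O[Si](C)(C)C | intermediate
8 | N-methoxy-N-methylacetamide | CC(=O)N(C)OC | starting material
9 | tethered ynone: as 7, with 4-oxopent-2-yn-1-yloxy in place of propargyloxy on silicon | CC1(C)CC[C@H](O[Si](OCC#CC(C)=O)(C(C)C)C(C)C)C(C)=C1O[Si](C)(C)C | intermediate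
10 | Michael adduct: ring A ketone with quaternary C10; O1 and the C11 oxygen joined by Si(iPr)2 in a seven-membered ring through C1, C10, C9, C11; exocyclic C9=C8, (E) (acetyl cis to C10) | CC1(C)CC[C@@H]2O[Si](C(C)C)(C(C)C)OC/C(=C/C(C)=O)[C@]2(C)C1=O | intermediate (not isolated)
11 | tethered ketol: ring B closed (5α-OH, C7 ketone, C8=C9), seven-membered O1–Si–O–C11 ring intact | O=C1C[C@@]2(O)C(C)(C)CC[C@@H]3O[Si](C(C)C)(C(C)C)OCC(=C1)[C@@]32C | intermediate (not isolated)
12 | 11-hydroxy enone: trans-fused rings A/B, 4,4,10β-trimethyl, C7 ketone, C8=C9, C9–CH2OH; O1(α) and O5(α) bridged by Si(iPr)2 | O=C1C[C@@]2(O[Si](C(C)C)(C(C)C)O3)C(C)(C)CC[C@H]3[C@]2(C)C(CO)=C1 | intermediate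
13 | prop-2-en-1-yl prop-2-enoate | C=CC(=O)OCC=C | starting material
14 | methyl 2-oxoacetate | COC(=O)C=O | starting material
15 | 1-allyl 4-methyl 3-hydroxy-2-methylidenebutanedioate (racemic) | C=C(C(O)C(=O)OC)C(=O)OCC=C | intermediate
16 | 1-allyl 4-methyl (2Z)-2-(bromomethyl)but-2-enedioate | BrC/C(=C\C(=O)OC)C(=O)OCC=C | intermediate
17 | hydroxy keto diester: as 12 but C8–C9 saturated (8β-H, 9α-H), C8 bears CH(CO2Me)–C(=CH2)–CO2allyl (C14 epimers), C9 bears CH2OH | COC(=O)C(C(=C)C(=O)OCC=C)[C@@H]2C(=O)C[C@@]3(O[Si](C(C)C)(C(C)C)O4)C(C)(C)CC[C@H]4[C@]3(C)[C@H]2CO | intermediate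
18 | iodide: as 17 with C11–I | COC(=O)C(C(=C)C(=O)OCC=C)[C@@H]2C(=O)C[C@@]3(O[Si](C(C)C)(C(C)C)O4)C(C)(C)CC[C@H]4[C@]3(C)[C@H]2CI | intermediate
19 | butenolide: as 18 with C14 bearing CO2Me and 2-oxo-2,5-dihydrofuran-3-yl | COC(=O)C(C1=CCOC1=O)[C@@H]2C(=O)C[C@@]3(O[Si](C(C)C)(C(C)C)O4)C(C)(C)CC[C@H]4[C@]3(C)[C@H]2CI | intermediate
20 | 1α,5α-diol: 19 without the silylene | COC(=O)C(C1=CCOC1=O)[C@@H]2C(=O)C[C@@]3(O)C(C)(C)CC[C@H](O)[C@]3(C)[C@H]2CI | intermediate
21 | 1α,5α,7β-triol | COC(=O)C(C1=CCOC1=O)[C@@H]2[C@@H](O)C[C@@]3(O)C(C)(C)CC[C@H](O)[C@]3(C)[C@H]2CI | intermediate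
22 | 1α,7β-diacetate, 5α-ol | COC(=O)C(C1=CCOC1=O)[C@@H]2[C@@H](OC(C)=O)C[C@@]3(O)C(C)(C)CC[C@H](OC(C)=O)[C@]3(C)[C@H]2CI | intermediate
23 | spiro enol lactone: target skeleton with C15=C16 in place of the epoxide | COC(=O)[C@H]1[C@@H]2[C@@H](OC(C)=O)C[C@@]3(O)C(C)(C)CC[C@H](OC(C)=O)[C@]3(C)[C@H]2C[C@]12C(=O)OC=C2 | intermediate
24 | bromo lactol: 15-bromo (face of C11), 16-hydroxy (C16 epimers) | COC(=O)[C@H]1[C@@H]2[C@@H](OC(C)=O)C[C@@]3(O)C(C)(C)CC[C@H](OC(C)=O)[C@]3(C)[C@H]2C[C@]12C(=O)OC(O)[C@H]2Br | intermediate
25 | spirocaesalmin | COC(=O)[C@H]1[C@@H]2[C@@H](OC(C)=O)C[C@@]3(O)C(C)(C)CC[C@H](OC(C)=O)[C@]3(C)[C@H]2C[C@]12C(=O)O[C@@H]1O[C@@H]12 | target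

Total step count: 16. Longest linear sequence: 14 steps (steps 1–5 and 8–16); steps 6–7 make the side-chain reagent.

**Steps most likely to fail**

Step 5. The cascade may fail in three ways: proton transfer from the acetyl group or fluoride attack on the silyl ketal may compete with the Michael addition; the allenolate may be protonated to the wrong alkene geometry; or the aldol may not close. The fallback makes the two bonds in two known operations, setting out from 9. A Mukaiyama–Michael addition promoted by TiCl4 (CH2Cl2, −78 °C) should give the (E)-enone 10 together with its (Z)-isomer F1. LiN(SiMe3)2 (THF, −78 → 0 °C) with catalytic PhSLi, whose reversible conjugate addition interconverts F1 and 10, then deprotonates the acetyl group; aldol closure and silyl transfer should lead to 12, where the route is rejoined.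

Step 14. The dienolate may alkylate with poor facial control at C13, or on oxygen or at the γ-carbon, and C14 epimerization may be too slow to funnel the material. The fallback sets out from 22: the butenolide is silylated (iPr3SiOTf, Et3N, CH2Cl2) to the 2-silyloxyfuran F3, and ring C is closed by silver-assisted alkylation of the silyloxyfuran with the primary iodide (AgOCOCF3, CH2Cl2, −40 °C). The bulky silyloxy group now enforces the same allylic-strain bias without a free dienolate, and loss of the silyl group returns the route at 23.

Step 8. The C11 lithium alkoxide may be alkylated on oxygen, the enolate may attack the CH2Br terminus directly (SN2 instead of SN2′), or the enolate may equilibrate. The fallback sets out from 12: after the same reduction the enolate and the alkoxide are trapped with Me3SiCl/Et3N as the bis-silyl compound F2. Its silyl enol ether is then coupled with 16 under ZnBr2 (CH2Cl2, −20 °C), a Lewis-acid SN2′ allylation with no free alkoxide or basic enolate present. K2CO3/MeOH removes the O11 silyl group and the route is rejoined at 17.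

Further compounds
F1 | step 5 | (Z)-isomer of Michael adduct 10 (acetyl trans to C10) | CC1(C)CC[C@@H]2O[Si](C(C)C)(C(C)C)OC/C(=C\C(C)=O)[C@]2(C)C1=O
F2 | step 8 | bis-silyl compound: C7–C8 trimethylsilyl enol ether of reduced 12 (9α-H) with O11 trimethylsilyl ether | C[Si](C)(C)OC1=C[C@H](CO[Si](C)(C)C)[C@@]2(C)[C@@H]3CCC(C)(C)[C@]2(O[Si](C(C)C)(C(C)C)O3)C1
F3 | step 14 | 2-(triisopropylsilyloxy)furan derived from the butenolide of 22 | COC(=O)C(c1ccoc1O[Si](C(C)C)(C(C)C)C(C)C)[C@@H]2[C@@H](OC(C)=O)C[C@@]3(O)C(C)(C)CC[C@H](OC(C)=O)[C@]3(C)[C@H]2CI
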